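**Plan**
1. Numbering used throughout: C1 (cyclobutane CH bearing octyl), C2, C3=C4, C5 (C–OH), C6 (C–CO2H), C7, C8 (CHOH), C9, C10 (CH2), C11, C12, C13. Rings: cyclobutane C1–C2–C12–C11, ring B C2–C3–C4–C5–C13–C12, cyclopentane C9–C10–C11–C12–C13, ring C C5–C6–C7–C8–C9–C13.
2. Retrosynthesis, late part: ring C is cut at C6=C7 (ring-closing metathesis); the C5–O bond is removed with allylic transposition (singlet-oxygen ene on C5=C6); C5=C6 goes back to a C5 ketone, and C3=C4 to a saturated ketone.
3. Core disconnection: C10–C11 and C12–C13 are cut together, as a (3+2) cycloaddition of the cyclobutene C11=C12 with the cyclopropane carbons C9/C10/C13 of a vinylcyclopropane whose vinyl carbon is C5, tethered to C2 through C4–C3.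
4. Enabling feature: the cyclopentane shares edge C11–C12 with a strained four-membered ring and edge C12–C13 with ring B, and C13 sits next to C5, which can be carried as an alkene carbon that activates a C9–C10–C13 cyclopropane.
5. Forward order: cyclobutene (C1, C2, C11, C12) from the 2-pyranone photoproduct, chain extension to a ketophosphonate, olefination with the C8 aldehyde, cyclopropanation, methylenation, then cyclopentane and ring B in one step, ring C last.
6. Stereochemistry: C1/C2 by ligand-controlled allylic alkylation; C8 from (R)-but-3-ene-1,2-diol; C9/C13 from C8 (Felkin–Anh cyclopropanation, trans); C11/C12/C13 in the cycloaddition (tether-directed face, retention at C13); C5 by convex-face singlet oxygen.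

Key step: step 12

Remark: the absolute sense of induction in step 2 is assumed to follow the ligand enantiomer; the enantiomer that gives (1R,4R)-5 is used.
Remark: 2 is racemic (both enantiomers converge in step 2) and 23 is an E/Z mixture (both isomers converge in step 16).

**Route**

Step 1
Reactants: 1 2H-pyran-2-one
Product: 2 rac-2-oxabicyclo[2.2.0]hex-5-en-3-one
Conditions: hν (300 nm), Et2O (dilute), −10 °C
Reagents that add atoms: none
Why: Photochemical 4π electrocyclisation (disrotatory) of the pyranone diene should give the cis-fused bicyclic lactone, racemic because no control element is present.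

Step 2
Reactants: 2 rac-2-oxabicyclo[2.2.0]hex-5-en-3-one; 3 n-octylmagnesium bromide
Product: 5 (1R,4R)-4-octylcyclobut-2-ene-1-carboxylic acid, via di-n-octylzinc 4 (not isolated)
Conditions: 3 (2.4 equiv), ZnCl2 (1.2 equiv), Et2O, 0 °C → rt, 1,4-dioxane, filtration; then 2, Pd2(dba)3·CHCl3 (2.5 mol %), TADDOL-derived phosphoramidite ligand (6 mol %), THF, −20 °C; aq. HCl
Reagents that add atoms: none
Why: Palladium-catalysed asymmetric allylic alkylation with a dialkylzinc: both enantiomers of 2 ionise to one meso π-allyl palladium carboxylate, the chiral ligand selects one enantiotopic terminus, and octyl is transferred through the metal to the face anti to the carboxylate, which should set C1 and C2 trans in one absolute sense.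

Step 3
Reactants: 5 (1R,4R)-4-octylcyclobut-2-ene-1-carboxylic acid
Product: 6 [(1R,4R)-4-octylcyclobut-2-en-1-yl]methanol
Conditions: LiAlH4, Et2O, 0 °C → rt; aq. NaOH work-up
Reagents that add atoms: none
Why: Hydride reduction of the acid to the primary alcohol, run cold because the cyclobutene acid is prone to conrotatory ring opening; the ring alkene and both stereocentres are not touched.

Step 4
Reactants: 6 [(1R,4R)-4-octylcyclobut-2-en-1-yl]methanol
Product: 7 (3R,4R)-3-(iodomethyl)-4-octylcyclobut-1-ene
Conditions: I2, PPh3, imidazole, CH2Cl2, 0 °C, dark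
Reagents that add atoms: iodine, II
Why: Appel-type iodination by SN2 displacement of the activated primary oxygen; no stereocentre is involved.

Step 5
Reactants: 7 (3R,4R)-3-(iodomethyl)-4-octylcyclobut-1-ene; 8 dimethyl (2-oxopropyl)phosphonate
Product: 9 dimethyl {2-oxo-4-[(1R,4R)-4-octylcyclobut-2-en-1-yl]butyl}phosphonate
Conditions: 8, NaH, THF, 0 °C; n-BuLi, 0 °C; then 7, 0 °C → rt; aq. NH4Cl
Reagents that add atoms: none
Why: γ-Alkylation of the β-ketophosphonate dianion, whose terminal carbanion is the more reactive site, by SN2 on the primary iodide.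

Step 6
Reactants: 10 (R)-but-3-ene-1,2-diol
Product: 11 (R)-3,4-bis[(tert-butyldimethylsilyl)oxy]but-1-ene
Conditions: TBSCl (2.4 equiv), imidazole, DMF, rt
Reagents that add atoms: tert-butyldimethylsilyl chloride, CC(C)(C)[Si](C)(C)Cl
Why: Silylation of both hydroxyl groups; the stereocentre is not involved.

Step 7
Reactants: 11 (R)-3,4-bis[(tert-butyldimethylsilyl)oxy]but-1-ene
Product: 12 (R)-2-[(tert-butyldimethylsilyl)oxy]but-3-en-1-ol
Conditions: HF·pyridine, pyridine, THF, 0 °C
Reagents that add atoms: none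
Why: Selective cleavage of the less hindered primary silyl ether by buffered fluoride, the secondary allylic silyl ether reacting much more slowly.

Step 8
Reactants: 12 (R)-2-[(tert-butyldimethylsilyl)oxy]but-3-en-1-ol
Product: 13 (R)-2-[(tert-butyldimethylsilyl)oxy]but-3-enal
Conditions: Dess–Martin periodinane, NaHCO3, CH2Cl2, 0 °C → rt; used at once
Reagents that add atoms: none
Why: Dess–Martin oxidation under buffered, non-basic conditions should keep the epimerisable α-silyloxy β,γ-unsaturated aldehyde intact.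

Step 9
Reactants: 9 dimethyl {2-oxo-4-[(1R,4R)-4-octylcyclobut-2-en-1-yl]butyl}phosphonate; 13 (R)-2-[(tert-butyldimethylsilyl)oxy]but-3-enal
Product: 14 (4E,6R)-6-[(tert-butyldimethylsilyl)oxy]-1-[(1R,4R)-4-octylcyclobut-2-en-1-yl]octa-4,7-dien-3-one
Conditions: Ba(OH)2 (activated), THF/H2O 40:1, 0 °C → rt
Reagents that add atoms: none
Why: Horner–Wadsworth–Emmons olefination of the stabilised ketophosphonate anion should give the (E)-enone under mild Ba(OH)2 activation that the sensitive aldehyde tolerates.

Step 10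
Reactants: 14 (4E,6R)-6-[(tert-butyldimethylsilyl)oxy]-1-[(1R,4R)-4-octylcyclobut-2-en-1-yl]octa-4,7-dien-3-one
Product: 15 1-{(1S,2S)-2-[(R)-1-[(tert-butyldimethylsilyl)oxy]prop-2-en-1-yl]cyclopropyl}-3-[(1R,4R)-4-octylcyclobut-2-en-1-yl]propan-1-one
Conditions: Me3S(O)I, NaH, DMSO, rt
Reagents that add atoms: trimethylsulfoxonium iodide, C[S+](C)(C)=O.[I-]
Why: Corey–Chaykovsky cyclopropanation: the sulfoxonium ylide adds to C9 anti to the C8 silyloxy group in the Felkin–Anh conformer (C–O perpendicular to the enone plane, H inside) and the enolate closes the ring by 3-exo-tet displacement, which should give the trans-cyclopropane and set C9 and C13 from C8.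

Step 11
Reactants: 15 cyclopropyl ketone (name as in step 10)
Product: 16 tert-butyldimethyl{[(R)-1-{(1S,2S)-2-{4-[(1R,4R)-4-octylcyclobut-2-en-1-yl]but-1-en-2-yl}cyclopropyl}prop-2-en-1-yl]oxy}silane
Conditions: Ph3PCH3Br, KOtBu, THF, 0 °C → rt
Reagents that add atoms: methyltriphenylphosphonium bromide, C[P+](c1ccccc1)(c1ccccc1)c1ccccc1.[Br-]
Why: Wittig methylenation of the ketone installs the 1,1-disubstituted alkene (C5=CH2) that activates the cyclopropane; the cyclopropyl α-hydrogen is not acidic enough to epimerise.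

Step 12
Reactants: 16 vinylcyclopropane with the cyclobutene tethered at the vinyl α-carbon C5 (name as in step 11)
Product: 17 tricyclic 5-methylidene compound: cyclobutane C1–C2–C12–C11 (octyl on C1), cyclohexane C2–C3–C4–C5–C13–C12 (exocyclic C5=CH2), cyclopentane C9–C10–C11–C12–C13 (C9 bears (R)-CH(OTBS)CH=CH2); H on C2, C11, C12, C13 mutually cis, octyl on that same face, C9–H trans to C13–H (all as in the target)
Conditions: [Rh(dppp)]SbF6 (10 mol %; dppp = Ph2P(CH2)3PPh2), ClCH2CH2Cl (0.02 M), 65 °C, argon
Reagents that add atoms: none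
Why: Monovalent rhodium binds the C5=CH2 alkene and inserts into the less hindered C13–C10 cyclopropane bond to give a trivalent π-allyl (C13–C5–CH2)/σ-alkyl (C10) rhodacycle; the tethered cyclobutene C11=C12 inserts into Rh–C10 (C10–C11 bond) and reductive elimination at the allyl terminus C13 forms C12–C13. The closest known reaction type is the rhodium-catalysed intramolecular (3+2) cycloaddition of vinylcyclopropanes that carry the alkene tether on the α-carbon of the vinyl group, here run with a strained ring alkene as the two-carbon partner. Ring B (six-membered) closes through the C12–C13 bond with the C5 methylidene left exocyclic, and the cyclopentane closes by insertion followed by the same reductive elimination, a formal (3+2) mode. C11 and C12 are set by syn addition to the cyclobutene face that carries the C2 tether, which is the face anti to the C1 octyl group and gives cis ring fusions. C13 is set with retention (rhodium replaces C10, then C12 replaces rhodium), so the trans relation of the cyclopropane substituents becomes the trans C5/C8-branch relation on the cyclopentane, and C9 is untouched. The step needs cleavage of C13–C10 and not C13–C9 (the C9 substituent hinders the other bond), (3+2) in place of a bridged (5+2) closure (the α-tether makes the seven-membered alternative strained) and survival of the cyclobutene, which its all-sp3 trans-3,4-dialkyl substitution and a temperature below 70 °C should secure.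

Step 13
Reactants: 17 tricyclic 5-methylidene compound
Product: 19 tricyclic C5 ketone (C5=O in place of C5=CH2 of 17), via C5 spiro-epoxide 18 (not isolated)
Conditions: m-CPBA (1.05 equiv), NaHCO3, CH2Cl2, 0 °C; then H5IO6, THF/H2O, rt
Reagents that add atoms: m-chloroperbenzoic acid, O=C(OO)c1cccc(Cl)c1; water, O (the ketone oxygen stems from one of the two, depending on the site of epoxide hydrolysis)
Why: The electron-rich 1,1-disubstituted alkene should be epoxidised in preference to the vinyl group (deactivated by the allylic silyloxy group), and periodic acid cleaves the epoxide through its diol to the ketone, so the facial course of the epoxidation is immaterial.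

Step 14
Reactants: 19 tricyclic C5 ketone
Product: 21 tricyclic enone (C3=C4–C5=O), via trimethylsilyl enol ether 20 (not isolated)
Conditions: LiN(iPr)2, THF, −78 °C; Me3SiCl, −78 → 0 °C; then Pd(OAc)2 (1.1 equiv), MeCN, rt
Reagents that add atoms: none
Why: Kinetic deprotonation at the C4 methylene (C13 is a hindered ring-fusion methine), silyl trapping and Saegusa–Ito oxidation (β-hydride elimination from the divalent palladium enolate) should introduce C3=C4 without epimerising C13.

Step 15
Reactants: 21 tricyclic enone; 22 triethyl 2-phosphonopropionate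
Product: 23 ethyl 2-(tricyclic C5-ylidene)propanoate (tetrasubstituted C5=C6 bearing CH3 and CO2Et, C3=C4 retained; E/Z mixture)
Conditions: 22, NaH, THF, 0 °C; then 21, 0 → 65 °C
Reagents that add atoms: none
Why: Horner–Wadsworth–Emmons olefination of the ketone with the α-methyl phosphonate should give the tetrasubstituted dienoate; the E/Z ratio does not matter because this geometry is erased in step 16.

Step 16
Reactants: 23 dienoate (E/Z mixture)
Product: 25 ethyl 2-(C5-hydroxy tricyclic C3-en-5-yl)acrylate (C5–OH on the face of H-13, C6(=CH2)CO2Et on the face of C9), via C5 hydroperoxide 24 (not isolated)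
Conditions: O2, tetraphenylporphyrin (1 mol %), visible light, CH2Cl2, 0 °C; then PPh3, 0 °C → rt
Reagents that add atoms: dioxygen, O=O
Why: Schenck ene reaction of singlet oxygen with the geminal selectivity of α,β-unsaturated esters (hydrogen taken from the methyl on C6, C–O bond made at the β-carbon C5) on the convex face anti to C9 should set C5; PPh3 then reduces the hydroperoxide.

Step 17
Reactants: 25 hydroxy acrylate
Product: 26 tetracyclic ethyl ester, C8 silyl ether (target skeleton with CO2Et and C8–OTBS)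
Conditions: second-generation Hoveyda–Grubbs catalyst RuCl2(=CH-C6H4-2-OiPr)(SIMes) (10 mol %), toluene, 80 °C, argon sparge
Reagents that add atoms: none
Why: Ring-closing metathesis of the acrylate methylene with the C8 vinyl group should close the six-membered ring C at C6=C7 with loss of ethylene; the two alkenes lie on the same side because step 16 left C6 syn to C9.

Step 18
Reactants: 26 tetracyclic ethyl ester, C8 silyl ether
Product: 28 CNP0106718.3 (C1R,C2S,C5R,C8S,C9S,C11R,C12R,C13S), via diol ethyl ester 27 (not isolated)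
Conditions: Bu4NF, THF, 0 °C → rt; then LiOH·H2O, THF/MeOH/H2O, rt → 40 °C; cold aq. HCl to pH 4
Reagents that add atoms: lithium hydroxide, [Li+].[OH-]
Why: Fluoride cleaves the secondary silyl ether and hydroxide saponifies the ethyl ester; lactonisation is impossible because C8–OH and the carboxyl group are trans across C6=C7, and the mildly acidic work-up should spare the doubly allylic tertiary alcohol.

**Compound list**
1 | 2H-pyran-2-one | O=C1C=CC=CO1 | starting material
2 | rac-2-oxabicyclo[2.2.0]hex-5-en-3-one (cis-fused, racemate, one enantiomer drawn) | O=C1O[C@@H]2C=C[C@H]12 | intermediate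
3 | n-octylmagnesium bromide | CCCCCCCC[Mg]Br | starting material
4 | di-n-octylzinc | CCCCCCCC[Zn]CCCCCCCC | intermediate
5 | (1R,4R)-4-octylcyclobut-2-ene-1-carboxylic acid | CCCCCCCC[C@@H]1C=C[C@H]1C(=O)O | intermediate
6 | [(1R,4R)-4-octylcyclobut-2-en-1-yl]methanol | CCCCCCCC[C@@H]1C=C[C@H]1CO | intermediate
7 | (3R,4R)-3-(iodomethyl)-4-octylcyclobut-1-ene | CCCCCCCC[C@@H]1C=C[C@H]1CI | intermediate
8 | dimethyl (2-oxopropyl)phosphonate | CC(=O)CP(=O)(OC)OC | starting material
9 | dimethyl {2-oxo-4-[(1R,4R)-4-octylcyclobut-2-en-1-yl]butyl}phosphonate | CCCCCCCC[C@@H]1C=C[C@H]1CCC(=O)CP(=O)(OC)OC | intermediate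
10 | (R)-but-3-ene-1,2-diol | OC[C@H](O)C=C | starting material
11 | (R)-3,4-bis[(tert-butyldimethylsilyl)oxy]but-1-ene | CC(C)(C)[Si](C)(C)OC[C@H](O[Si](C)(C)C(C)(C)C)C=C | intermediate
12 | (R)-2-[(tert-butyldimethylsilyl)oxy]but-3-en-1-ol | OC[C@H](O[Si](C)(C)C(C)(C)C)C=C | intermediate
13 | (R)-2-[(tert-butyldimethylsilyl)oxy]but-3-enal | O=C[C@H](O[Si](C)(C)C(C)(C)C)C=C | intermediate
14 | (4E,6R)-6-[(tert-butyldimethylsilyl)oxy]-1-[(1R,4R)-4-octylcyclobut-2-en-1-yl]octa-4,7-dien-3-one | CCCCCCCC[C@@H]1C=C[C@H]1CCC(=O)/C=C/[C@H](O[Si](C)(C)C(C)(C)C)C=C | intermediate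
15 | 1-{(1S,2S)-2-[(R)-1-[(tert-butyldimethylsilyl)oxy]prop-2-en-1-yl]cyclopropyl}-3-[(1R,4R)-4-octylcyclobut-2-en-1-yl]propan-1-one | CCCCCCCC[C@@H]1C=C[C@H]1CCC(=O)[C@H]2C[C@@H]2[C@H](O[Si](C)(C)C(C)(C)C)C=C | intermediate
16 | tert-butyldimethyl{[(R)-1-{(1S,2S)-2-{4-[(1R,4R)-4-octylcyclobut-2-en-1-yl]but-1-en-2-yl}cyclopropyl}prop-2-en-1-yl]oxy}silane | CCCCCCCC[C@@H]1C=C[C@H]1CCC(=C)[C@H]2C[C@@H]2[C@H](O[Si](C)(C)C(C)(C)C)C=C | intermediate
17 | tricyclic 5-methylidene compound (description in step 12) | CCCCCCCC[C@H]1[C@@H]2CCC(=C)[C@H]3[C@@H]2[C@@H]1C[C@@H]3[C@H](O[Si](C)(C)C(C)(C)C)C=C | intermediate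
18 | C5 spiro-epoxide of 17 (oxirane oxygen on the convex face; configuration immaterial) | CCCCCCCC[C@H]1[C@@H]2CC[C@]4(CO4)[C@H]3[C@@H]2[C@@H]1C[C@@H]3[C@H](O[Si](C)(C)C(C)(C)C)C=C | intermediate
19 | tricyclic C5 ketone | CCCCCCCC[C@H]1[C@@H]2CCC(=O)[C@H]3[C@@H]2[C@@H]1C[C@@H]3[C@H](O[Si](C)(C)C(C)(C)C)C=C | intermediate
20 | trimethylsilyl enol ether of 19 (C4=C5–OSiMe3) | CCCCCCCC[C@H]1[C@@H]2CC=C(O[Si](C)(C)C)[C@H]3[C@@H]2[C@@H]1C[C@@H]3[C@H](O[Si](C)(C)C(C)(C)C)C=C | intermediate
21 | tricyclic enone (C3=C4–C5=O) | CCCCCCCC[C@H]1[C@@H]2C=CC(=O)[C@H]3[C@@H]2[C@@H]1C[C@@H]3[C@H](O[Si](C)(C)C(C)(C)C)C=C | intermediate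
22 | triethyl 2-phosphonopropionate | CCOC(=O)C(C)P(=O)(OCC)OCC | starting material
23 | ethyl 2-(tricyclic C5-ylidene)propanoate, E/Z mixture at C5=C6 | CCCCCCCC[C@H]1[C@@H]2C=CC(=C(C)C(=O)OCC)[C@H]3[C@@H]2[C@@H]1C[C@@H]3[C@H](O[Si](C)(C)C(C)(C)C)C=C | intermediate
24 | C5 tertiary hydroperoxide carrying the acrylate unit | CCCCCCCC[C@H]1[C@@H]2C=C[C@](OO)(C(=C)C(=O)OCC)[C@H]3[C@@H]2[C@@H]1C[C@@H]3[C@H](O[Si](C)(C)C(C)(C)C)C=C | intermediate
25 | ethyl 2-(C5-hydroxy tricyclic C3-en-5-yl)acrylate | CCCCCCCC[C@H]1[C@@H]2C=C[C@](O)(C(=C)C(=O)OCC)[C@H]3[C@@H]2[C@@H]1C[C@@H]3[C@H](O[Si](C)(C)C(C)(C)C)C=C | intermediate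
26 | tetracyclic ethyl ester, C8 tert-butyldimethylsilyl ether | CCCCCCCC[C@H]1[C@@H]2C=C[C@]3(O)C(C(=O)OCC)=C[C@@H](O[Si](C)(C)C(C)(C)C)[C@H]4C[C@H]1[C@H]2[C@@H]43 | intermediate
27 | tetracyclic ethyl ester, C5,C8-diol | CCCCCCCC[C@H]1[C@@H]2C=C[C@]3(O)C(C(=O)OCC)=C[C@@H](O)[C@H]4C[C@H]1[C@H]2[C@@H]43 | intermediate
28 | CNP0106718.3 | CCCCCCCC[C@H]1[C@@H]2C=C[C@]3(O)C(C(=O)O)=C[C@@H](O)[C@H]4C[C@H]1[C@H]2[C@@H]43 | target

**Totals**
Total step count: 18. Longest linear sequence: 15 steps (steps 1–5, then 9–18).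

**Steps most likely to fail**

Step 12. What may go wrong: slow migratory insertion of the 1,2-disubstituted ring alkene into the Rh–C10 bond, β-hydride elimination of the rhodacycle to dienes, cleavage of the substituted C13–C9 bond, or thermal conrotatory opening of the cyclobutene on prolonged heating. The fallback sets out from iodide 7, with aldehyde 13 as second component, and returns at ketone 19. It makes the same two bonds by an intramolecular Pauson–Khand reaction, which adds C10 as a carbonyl group that is removed afterwards. Iodide 7 is alkylated with LiCH2CN (CH3CN, n-BuLi, THF, −78 °C) to 3-[(1R,4R)-4-octylcyclobut-2-en-1-yl]propanenitrile F1, and iBu2AlH (CH2Cl2, −78 °C, aqueous tartrate) gives 3-[(1R,4R)-4-octylcyclobut-2-en-1-yl]propanal F2. Aldehyde 13 is homologated (Seyferth–Gilbert reaction with dimethyl (1-diazo-2-oxopropyl)phosphonate, K2CO3, MeOH, 0 °C) to (R)-tert-butyldimethyl(pent-1-en-4-yn-3-yloxy)silane F3. Its lithium acetylide (n-BuLi, THF, −78 °C) adds to F2 to give the propargylic alcohol F4 (both C5 epimers; this centre is oxidised later). Co2(CO)8 and then N-methylmorpholine N-oxide (CH2Cl2, rt) should give the tricyclic cyclopentenone F5 (C10 ketone, C9=C13 alkene, C5 alcohol) by cycloaddition on the cyclobutene face that carries the tether. Conjugate reduction with Li in liquid NH3/THF (−78 °C, NH4Cl quench) should give the saturated C10 ketone F6 with the cis C12/C13 ring fusion and, C9 being epimerisable, the more stable trans C9/C13 arrangement. TsNHNH2 (EtOH, rt) gives the tosylhydrazone F7; catecholborane and then NaOAc·3H2O (CHCl3, reflux) give the C10-methylene C5-alcohol F8; Dess–Martin oxidation returns to ketone 19.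

Step 16. What may go wrong: hydrogen abstraction from C13–H in place of the C6 methyl group, attack of singlet oxygen on the wrong face of C5, or a slow reaction of the electron-poor dienoate that lets other alkenes be oxidised. The fallback sets out from enone 21 and returns at 26, so it also covers a sluggish olefination in step 15. It makes the C5–C6 bond intramolecularly so that the tether fixes C5. Cross-metathesis of the vinyl group of 21 with ethyl acrylate (second-generation Hoveyda–Grubbs catalyst, CH2Cl2, 40 °C) gives the (E)-γ-silyloxy enoate F9. PhSLi (THF, −78 → −20 °C) triggers a thiolate Michael addition followed by intramolecular aldol addition of the ester enolate (C6) to the C5 ketone from the side of C9, giving the β-phenylthio hydroxy ester F10 with ring C closed. Oxidation (m-CPBA, 1 equiv, CH2Cl2, −78 °C) gives the sulfoxide F11, and thermal syn-elimination (toluene, 90 °C, CaCO3) towards the acidic C6–H gives 26.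

Step 10. What may go wrong: low facial selectivity of the ylide addition, or deprotonation of the doubly activated C8–H with loss of configuration at C8 or isomerisation to a dienol ether. The fallback sets out from enone 14 and returns at ketone 15; it replaces substrate control by reagent control. Corey–Bakshi–Shibata reduction ((R)-2-methyl-CBS-oxazaborolidine, BH3·SMe2, THF, −30 °C) gives the (3S)-allylic alcohol F12. Hydroxyl-directed Simmons–Smith cyclopropanation (Et2Zn, CH2I2, CH2Cl2, −10 °C, limited reagent to spare the cyclobutene) delivers the methylene to the alkene face syn to the hydroxyl group in the conformer whose carbinol hydrogen eclipses the alkene, giving the cyclopropyl carbinol F13 with the C9/C13 configuration of 15. Dess–Martin oxidation returns to ketone 15.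

Further compounds
F1 | step 12 | 3-[(1R,4R)-4-octylcyclobut-2-en-1-yl]propanenitrile | CCCCCCCC[C@@H]1C=C[C@H]1CCC#N
F2 | step 12 | 3-[(1R,4R)-4-octylcyclobut-2-en-1-yl]propanal | CCCCCCCC[C@@H]1C=C[C@H]1CCC=O
F3 | step 12 | (R)-tert-butyldimethyl(pent-1-en-4-yn-3-yloxy)silane | C#C[C@H](O[Si](C)(C)C(C)(C)C)C=C
F4 | step 12 | (6R)-6-[(tert-butyldimethylsilyl)oxy]-1-[(1R,4R)-4-octylcyclobut-2-en-1-yl]oct-7-en-4-yn-3-ol (C3 epimers) | CCCCCCCC[C@@H]1C=C[C@H]1CCC(O)C#C[C@H](O[Si](C)(C)C(C)(C)C)C=C
F5 | step 12 | tricyclic cyclopentenone (C10 ketone, C9=C13, C5 alcohol) | CCCCCCCC[C@H]1[C@@H]2CCC(O)C3=C(C(=O)[C@H]1[C@H]23)[C@H](O[Si](C)(C)C(C)(C)C)C=C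
F6 | step 12 | saturated tricyclic C10 ketone, C5 alcohol | CCCCCCCC[C@H]1[C@@H]2CCC(O)[C@H]3[C@@H]2[C@@H]1C(=O)[C@@H]3[C@H](O[Si](C)(C)C(C)(C)C)C=C
F7 | step 12 | C10 tosylhydrazone of F6 | CCCCCCCC[C@H]1[C@@H]2CCC(O)[C@H]3[C@@H]2[C@@H]1C(=NNS(=O)(=O)c4ccc(C)cc4)[C@@H]3[C@H](O[Si](C)(C)C(C)(C)C)C=C
F8 | step 12 | tricyclic C5 alcohol with C10 methylene | CCCCCCCC[C@H]1[C@@H]2CCC(O)[C@H]3[C@@H]2[C@@H]1C[C@@H]3[C@H](O[Si](C)(C)C(C)(C)C)C=C
F9 | step 16 | ethyl (E)-4-[(tert-butyldimethylsilyl)oxy]-4-(tricyclic enone C9-yl)but-2-enoate | CCCCCCCC[C@H]1[C@@H]2C=CC(=O)[C@H]3[C@@H]2[C@@H]1C[C@@H]3[C@H](O[Si](C)(C)C(C)(C)C)/C=C/C(=O)OCC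
F10 | step 16 | tetracyclic C7-phenylthio C5-hydroxy ethyl ester (C6/C7 epimers) | CCCCCCCC[C@H]1[C@@H]2C=C[C@]3(O)C(C(=O)OCC)C(Sc5ccccc5)[C@@H](O[Si](C)(C)C(C)(C)C)[C@H]4C[C@H]1[C@H]2[C@@H]43
F11 | step 16 | sulfoxide of F10 | CCCCCCCC[C@H]1[C@@H]2C=C[C@]3(O)C(C(=O)OCC)C(S(=O)c5ccccc5)[C@@H](O[Si](C)(C)C(C)(C)C)[C@H]4C[C@H]1[C@H]2[C@@H]43
F12 | step 10 | (3S,4E,6R)-6-[(tert-butyldimethylsilyl)oxy]-1-[(1R,4R)-4-octylcyclobut-2-en-1-yl]octa-4,7-dien-3-ol | CCCCCCCC[C@@H]1C=C[C@H]1CC[C@H](O)/C=C/[C@H](O[Si](C)(C)C(C)(C)C)C=C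
F13 | step 10 | (S)-1-{(1S,2S)-2-[(R)-1-[(tert-butyldimethylsilyl)oxy]prop-2-en-1-yl]cyclopropyl}-3-[(1R,4R)-4-octylcyclobut-2-en-1-yl]propan-1-ol | CCCCCCCC[C@@H]1C=C[C@H]1CC[C@H](O)[C@H]2C[C@@H]2[C@H](O[Si](C)(C)C(C)(C)C)C=C
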